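## The problem

Compound 18 is a (2S,3S)-trans-2,3-diaryl-2,3-dihydro-1-benzofuran. The bicycle is numbered O1, C2, C3, C3a, C4–C7, C7a; ring A is the fused benzene ring, ring B the 3,4-dihydroxyphenyl group on C2, ring C the 3,5-dihydroxyphenyl group on C3, and ring D the resorcinol end of the (E)-styryl arm on C5. Only one five-membered ring has to be made, so the real task is the pair of adjacent benzylic stereocentres C2 and C3 in a molecule with no other stereocentre and no directing group. The trans arrangement is the more stable one, so either centre could set the other, but the absolute configuration must come from a reagent or catalyst. Several features will not survive rough treatment. The C2–O1 bond is a benzylic ether para to an oxygenated ring and can ionise under acid or open through a quinone methide once the ring B phenol is free. C3–H is doubly benzylic, the electron-rich stilbene is sensitive to acid, oxidants and light, and the catechol oxidises in air. Six phenols must therefore stay masked until the last step. The feature that opens the key step is that C2 (O1, ring B, H) and C3 (ring C, C3a, H) form exactly the pattern left when two aryl groups add anti across an (E)-2-arylvinylboron unit and boron is then exchanged for oxygen. In addition, C5 lies para to C7a, so a carboxyl group there can first activate C7a for ring closure by the C2 oxygen and later become the styryl carbon.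

## Retrosynthesis

**18 ⇒ 17.** The six O–H bonds are traced back to methyl ethers in 17. Methyl is chosen over benzyl or silyl because every aromatic building block is commercial in that form and because methyl ethers tolerate an aryllithium, palladium, peroxide, hydride and strong base. The price is one Lewis-acid step at the end that must spare C2–O1 and the stilbene.

**17 ⇒ 15 + 16.** The stilbene C=C is cut by a Horner–Wadsworth–Emmons disconnection into aldehyde 15 and commercial phosphonate 16. A Heck cut at a C5 halide was the neighbour, but a halide on ring A would compete with the triflate in the key step and would not activate C7a. The forward reaction must be (E)-selective, which benzylic phosphonates with aryl aldehydes are.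

**15 ⇒ 14 ⇒ 13.** The formyl group is traced through alcohol 14 to methyl ester 13. Two reliable redox steps are accepted because the ester is the group that makes the ring closure possible.

**13 ⇒ 12.** O1–C7a is cut, which leads back to the open-chain fluoro alcohol 12. Closing from a ring A phenol onto C2 would invert or ionise that centre, whereas attack of the C2 alkoxide on an activated aryl fluoride touches neither stereocentre. Precursor 12 is acyclic but already carries all four methoxylated rings and both centres.

**12 ⇒ 11.** The C2–O bond is traced to a C2–B bond in boronate 11. Oxidation of a boronic ester proceeds with retention, so the stereochemical problem is passed unchanged to the C–B compound.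

**11 ⇒ 5 + 9 + 7 (through 10).** Two bonds are cut, C2–ring B and C3–C3a. This leads back to the (E)-alkenylboronic ester 5, aryllithium 9 (which forms boronate complex 10 with 5) and aryl triflate 7. A cut of C2–C3 (a diarylmethyl anion plus an aldehyde) would give no control over either centre, and cutting only one aryl bond would leave a stereocentre to be made separately. The two-bond cut makes both centres in one catalyst-controlled, stereospecific event from three achiral pieces. The forward reaction must deliver anti addition, choose one alkene face, and outrun direct transfer of a group from boron to palladium.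

**5 ⇒ 3 + 2 (through 4); 2 ⇒ 1; 7 ⇒ 6; 9 ⇒ 8.** The C–B bond of 5 comes from syn hydroboration of alkyne 3 (catechol ester 4), followed by exchange onto the hindered cis-diol 2. Diol 2 is made from dione 1, triflate 7 from phenol 6 and aryllithium 9 from bromide 8, all commercial.

## Roads not taken

**Alternative 1:** The cut is C3–C3a, made by ring contraction of the (S)-flavanone A1. The trivalent iodine reagent PhI(OH)OTs in trimethyl orthoformate and methanol makes ring A carbon C4a migrate from C4 to C3, so the pyranone contracts and C4 remains as the methyl ester of A2.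
- Merits: flavanones of this kind are accessible in enantioenriched form, the shift places the ester trans to ring B, the reagents are cheap and metal-free, and the bromide is a handle for a later Heck reaction.
- Weak points: the electron-rich ring B on C2 is itself a good migrating group, so a competing 2,3-shift and simple dehydrogenation are to be expected. C2 of A1 can racemise by reversible retro-oxa-Michael opening. Above all, A2 carries a carboxylate where 18 needs ring C. Replacing it requires a decarboxylative arylation through a C3 radical (for example the N-hydroxyphthalimide ester with an arylzinc reagent and NiCl2·glyme), in which C3 is reset only by the trans preference.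
- Comparison: the key step is simpler and cheaper than the chosen one, which needs an organolithium, a ferrocenyl ligand and a boron auxiliary. Against that, the chosen plan has all three aryl–carbon bonds at C2 and C3 in place directly after its key step and does not rebuild a centre through a radical.

**Alternative 2:** O1–C7a and C3–C3a are cut together, leading to the enantiopure trans-epoxide A3 and the silylaryl triflate A4. CsF releases the aryne from A4, the epoxide oxygen adds to the aryne carbon remote from chlorine, the oxonium ion opens at the carbon bearing ring C, and the aryl anion closes on it to give A5.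
- Merits: this is the most convergent ring construction, with both ring bonds formed in one step, no organometallic reagent, and a C2 configuration that can come from an established asymmetric epoxidation.
- Weak points: the tethered aryl anion cannot attack from the rear, so closure must pass through an open benzylic cation. C3 is then set only by the trans preference. A 3,5-dimethoxyphenyl group stabilises that cation poorly because both methoxy groups are meta, so ring B has to be deactivated as its bis-mesylate to steer the opening. Aryne regiocontrol costs a sacrificial chlorine. A hydrodechlorination and a second kind of deprotection then precede the shared endgame.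
- Comparison: this road builds the heterocycle in one step where the chosen plan needs three from coupling to ring closure. The chosen plan sets against it a mechanism that dictates both centres and substrates with nothing to remove later except the recoverable boron ligand.

**Alternative 3:** Only O1–C7a is cut at the ring stage, as in the chosen plan, but the stereocentres come from the racemic ketone A6. RuCl(p-cymene)[(S,S)-TsDPEN] in HCO2H/Et3N reduces the carbonyl group while the acidic C3–H epimerises (dynamic kinetic resolution). K2CO3 in DMF then closes the ring to A7, which is identical with ester 13 of the chosen route.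
- Merits: the sequence is short, the catalyst robust, and there is no cryogenic step and no auxiliary. A6 should be reachable by ketone α-arylation, and the road shares every later step with the chosen one. In step count it is at least equal and in scalability better.
- Weak point: the catalyst sets the carbinol centre reliably, but the C3 configuration depends on its telling apart two aryl groups on the α-carbon, which differ only in substitution pattern. Every molecule reduced as the syn isomer ends as the cis-dihydrobenzofuran.
- Comparison: in the chosen plan the relative configuration follows from the mechanism (anti addition to an (E)-alkene), so only one selectivity, the alkene face, has to be won from the catalyst. Because Alternative 3 converges on 12, it is kept as the fallback for the key step.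

Key step: step 4

Assumption: the (Rp,Rp) enantiomer of the MandyPhos ligand is taken to give the (1S,2S) boronate 11; if a first run shows the antipode, the equally available (Sp,Sp) ligand is used with nothing else changed.

Assumption: addition of AlMe3 to dione 1 is taken to favour the cis (meso) diol 2, the only isomer able to form the cyclic boronic ester.

## Route

Step 1
Reactants: 1 acenaphthylene-1,2-dione (acenaphthoquinone)
Product: 2 (1R,2S)-1,2-dimethyl-1,2-dihydroacenaphthylene-1,2-diol (cis, meso)
Conditions: AlMe3 (3 equiv), toluene, 0 °C → rt; aq. Rochelle salt; recrystallisation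
Reagents that add atoms: trimethylaluminium, C[Al](C)C
Why: Twofold 1,2-addition of a methylaluminium reagent to the 1,2-dione; the second methyl group is expected to enter anti to the bulky aluminium alkoxide formed first, giving the cis diol, and any trans isomer is removed by crystallisation.

Step 2
Reactants: 3 1-ethynyl-3,5-dimethoxybenzene; 2 (1R,2S)-1,2-dimethyl-1,2-dihydroacenaphthylene-1,2-diol
Product: 5 cyclic cis-1,2-dimethylacenaphthene-1,2-diyl ester of (E)-2-(3,5-dimethoxyphenyl)ethenylboronic acid, via alkenyl catecholboronate 4 (not isolated)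
Conditions: catecholborane (1.1 equiv), Cy2BH (5 mol%), THF, rt; then 2 (1.0 equiv), rt; aq. NaHCO3 wash
Reagents that add atoms: catecholborane, B1Oc2ccccc2O1
Why: Dialkylborane-catalysed hydroboration of a terminal alkyne adds B–H syn and anti-Markovnikov, which fixes the (E) geometry of 4. Transesterification of the labile aryl ester with the aliphatic cis-diol 2 then gives the more stable dialkoxy chelate 5 and releases catechol, which is washed out with base.

Step 3
Reactants: 6 methyl 4-fluoro-3-hydroxybenzoate
Product: 7 methyl 4-fluoro-3-[(trifluoromethylsulfonyl)oxy]benzoate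
Conditions: Tf2O (1.2 equiv), pyridine, CH2Cl2, 0 °C
Reagents that add atoms: trifluoromethanesulfonic anhydride, O=S(=O)(OS(=O)(=O)C(F)(F)F)C(F)(F)F
Why: O-Sulfonylation of a phenol; the ester and the aryl fluoride are inert under these conditions.

Step 4
Reactants: 8 4-bromo-1,2-dimethoxybenzene; 5 cyclic cis-1,2-dimethylacenaphthene-1,2-diyl ester of (E)-2-(3,5-dimethoxyphenyl)ethenylboronic acid; 7 methyl 4-fluoro-3-[(trifluoromethylsulfonyl)oxy]benzoate
Product: 11 methyl 3-[(1S,2S)-2-(3,4-dimethoxyphenyl)-1-(3,5-dimethoxyphenyl)-2-(6b,9a-dimethyl-6b,9a-dihydroacenaphtho[1,2-d][1,3,2]dioxaborol-8-yl)ethyl]-4-fluorobenzoate, via (3,4-dimethoxyphenyl)lithium 9 (not isolated), via lithium boronate complex 10 (not isolated)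
Conditions: 8, t-BuLi (2.0 equiv), Et2O, −78 °C; then 5, −78 °C → rt; evaporate; 7 (1.1 equiv), Pd(OAc)2 (2 mol%), (Rp,Rp)-MandyPhos (2.4 mol%), KOTf (2 equiv), THF, 60 °C
Reagents that add atoms: none
Why: Bromine–lithium exchange gives aryllithium 9, which adds to the boron of 5 to form the four-coordinate boronate 10; oxidative addition of triflate 7 to zerovalent palladium (formed in the flask from Pd(OAc)2 and the bisphosphine) gives a cationic aryl complex of divalent palladium that binds the alkene of 10. This triggers a 1,2-metallate shift in which the 3,4-dimethoxyphenyl group moves from boron to the boron-bearing carbon anti to palladium, and reductive elimination with retention then joins ring A to the other carbon. The closest known reaction type is the enantioselective palladium-catalysed conjunctive cross-coupling of 2-substituted alkenylboron ate complexes with aryl triflates; no ring is closed. Because the shift is anti to palladium and the reductive elimination is stereoretentive, the two aryl groups add anti across the (E)-alkene, so the relative configuration of the two new centres is set by the mechanism and is the one that becomes trans after oxidation and ring closure. The absolute configuration of both centres is decided in a single event, the choice of alkene face by the palladium–MandyPhos complex. The step needs the metallate shift to beat direct Suzuki–Miyaura transfer of the alkenyl or aryl group from boron, which the hindered diol ligand on boron secures by slowing transmetallation. It also needs a halide-poor medium, which KOTf secures by sequestering the LiBr left by the exchange. The ester and fluoride of 7 are safe because no free aryllithium remains once 10 has formed.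

Step 5
Reactants: 11 methyl 3-[(1S,2S)-2-(3,4-dimethoxyphenyl)-1-(3,5-dimethoxyphenyl)-2-(6b,9a-dimethyl-6b,9a-dihydroacenaphtho[1,2-d][1,3,2]dioxaborol-8-yl)ethyl]-4-fluorobenzoate
Product: 12 methyl 3-[(1S,2S)-2-(3,4-dimethoxyphenyl)-1-(3,5-dimethoxyphenyl)-2-hydroxyethyl]-4-fluorobenzoate
Conditions: NaBO3·4H2O (5 equiv), THF/H2O (1:1), rt
Reagents that add atoms: sodium perborate, [Na+].[Na+].O[B-]1(O)OO[B-](O)(O)OO1
Why: Boronate oxidation: the peroxide adds to boron and the benzylic carbon migrates from boron to oxygen with retention, so the carbinol configuration follows from 11. The weakly basic perborate medium should spare the methyl ester and the aryl fluoride, and diol 2 is recovered.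

Step 6
Reactants: 12 methyl 3-[(1S,2S)-2-(3,4-dimethoxyphenyl)-1-(3,5-dimethoxyphenyl)-2-hydroxyethyl]-4-fluorobenzoate
Product: 13 methyl (2S,3S)-2-(3,4-dimethoxyphenyl)-3-(3,5-dimethoxyphenyl)-2,3-dihydro-1-benzofuran-5-carboxylate
Conditions: NaH (1.2 equiv), DMF, 0 °C → rt
Reagents that add atoms: none
Why: Intramolecular nucleophilic aromatic substitution: 5-exo attack of the secondary alkoxide on the fluorine-bearing carbon, activated by the para ester through a Meisenheimer intermediate, forms O1–C7a. No bond at C2 or C3 is broken, so the anti array of 12 becomes the trans ring, which is also the more stable isomer.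

Step 7
Reactants: 13 methyl (2S,3S)-2-(3,4-dimethoxyphenyl)-3-(3,5-dimethoxyphenyl)-2,3-dihydro-1-benzofuran-5-carboxylate
Product: 14 [(2S,3S)-2-(3,4-dimethoxyphenyl)-3-(3,5-dimethoxyphenyl)-2,3-dihydro-1-benzofuran-5-yl]methanol
Conditions: i-Bu2AlH (3 equiv), CH2Cl2, −78 → 0 °C; aq. Rochelle salt
Reagents that add atoms: none
Why: Hydride reduction of an aryl ester to the benzylic alcohol; aryl methyl ethers and the cyclic benzylic ether are not attacked at this temperature.

Step 8
Reactants: 14 [(2S,3S)-2-(3,4-dimethoxyphenyl)-3-(3,5-dimethoxyphenyl)-2,3-dihydro-1-benzofuran-5-yl]methanol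
Product: 15 (2S,3S)-2-(3,4-dimethoxyphenyl)-3-(3,5-dimethoxyphenyl)-2,3-dihydro-1-benzofuran-5-carbaldehyde
Conditions: MnO2 (10 equiv), CH2Cl2, rt
Reagents that add atoms: none
Why: Selective oxidation of a primary benzylic alcohol with manganese dioxide; it stops at the aldehyde and should leave the C2–H and C3–H bonds of the dihydrofuran untouched.

Step 9
Reactants: 15 (2S,3S)-2-(3,4-dimethoxyphenyl)-3-(3,5-dimethoxyphenyl)-2,3-dihydro-1-benzofuran-5-carbaldehyde; 16 diethyl [(3,5-dimethoxyphenyl)methyl]phosphonate
Product: 17 (2S,3S)-2-(3,4-dimethoxyphenyl)-3-(3,5-dimethoxyphenyl)-5-[(E)-2-(3,5-dimethoxyphenyl)ethenyl]-2,3-dihydro-1-benzofuran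
Conditions: 16 (1.2 equiv), KOt-Bu (1.3 equiv), THF, 0 °C → rt, in the dark
Reagents that add atoms: none
Why: Horner–Wadsworth–Emmons olefination; the benzylic phosphonate anion and an aryl aldehyde give the (E)-stilbene through the thermodynamically controlled elimination. C3–H is not acidic enough to be removed by the alkoxide at this temperature.

Step 10
Reactants: 17 (2S,3S)-2-(3,4-dimethoxyphenyl)-3-(3,5-dimethoxyphenyl)-5-[(E)-2-(3,5-dimethoxyphenyl)ethenyl]-2,3-dihydro-1-benzofuran
Product: 18 5-[(E)-2-[(2S,3S)-2-(3,4-dihydroxyphenyl)-3-(3,5-dihydroxyphenyl)-2,3-dihydro-1-benzofuran-5-yl]ethenyl]benzene-1,3-diol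
Conditions: BBr3 (12 equiv), CH2Cl2, −78 → 0 °C; then MeOH, H2O; work-up under argon
Reagents that add atoms: none
Why: Lewis-acid cleavage of aryl methyl ethers: boron coordinates each methoxy oxygen and bromide removes the methyl group by SN2. The dialkyl-type ether oxygen O1 is flanked by an aryl ring and a secondary carbon and is expected to be cleaved more slowly than the six unhindered methyl ethers at low temperature.

## Compound list

1 | acenaphthylene-1,2-dione | O=C1C(=O)c2cccc3cccc1c23 | starting material
2 | (1R,2S)-1,2-dimethyl-1,2-dihydroacenaphthylene-1,2-diol (cis, meso) | O[C@@]1(C)c2cccc3cccc(c23)[C@@]1(C)O | intermediate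
3 | 1-ethynyl-3,5-dimethoxybenzene | C#Cc1cc(OC)cc(OC)c1 | starting material
4 | 2-[(E)-2-(3,5-dimethoxyphenyl)ethenyl]-1,3,2-benzodioxaborole | COc1cc(OC)cc(c1)/C=C/B1Oc2ccccc2O1 | intermediate (not isolated)
5 | 8-[(E)-2-(3,5-dimethoxyphenyl)ethenyl]-6b,9a-dimethyl-6b,9a-dihydroacenaphtho[1,2-d][1,3,2]dioxaborole (cyclic ester of the alkenylboronic acid with cis-diol 2) | COc1cc(OC)cc(c1)/C=C/B1O[C@@]2(C)c3cccc4cccc(c34)[C@@]2(C)O1 | intermediate
6 | methyl 4-fluoro-3-hydroxybenzoate | COC(=O)c1ccc(F)c(O)c1 | starting material
7 | methyl 4-fluoro-3-[(trifluoromethylsulfonyl)oxy]benzoate | COC(=O)c1ccc(F)c(OS(=O)(=O)C(F)(F)F)c1 | intermediate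
8 | 4-bromo-1,2-dimethoxybenzene | COc1ccc(Br)cc1OC | starting material
9 | (3,4-dimethoxyphenyl)lithium | [Li]c1ccc(OC)c(OC)c1 | intermediate (not isolated)
10 | lithium (3,4-dimethoxyphenyl)[(E)-2-(3,5-dimethoxyphenyl)ethenyl]boronate of cis-diol 2 (four-coordinate boron, configuration at boron undefined) | [Li+].COc1cc(OC)cc(c1)/C=C/[B-]1(c2ccc(OC)c(OC)c2)O[C@@]2(C)c3cccc4cccc(c34)[C@@]2(C)O1 | intermediate (not isolated)
11 | methyl 3-[(1S,2S)-2-(3,4-dimethoxyphenyl)-1-(3,5-dimethoxyphenyl)-2-(6b,9a-dimethyl-6b,9a-dihydroacenaphtho[1,2-d][1,3,2]dioxaborol-8-yl)ethyl]-4-fluorobenzoate | COC(=O)c1ccc(F)c(c1)[C@H](c1cc(OC)cc(OC)c1)[C@@H](c1ccc(OC)c(OC)c1)B1O[C@@]2(C)c3cccc4cccc(c34)[C@@]2(C)O1 | intermediate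
12 | methyl 3-[(1S,2S)-2-(3,4-dimethoxyphenyl)-1-(3,5-dimethoxyphenyl)-2-hydroxyethyl]-4-fluorobenzoate | COC(=O)c1ccc(F)c(c1)[C@H](c1cc(OC)cc(OC)c1)[C@@H](c1ccc(OC)c(OC)c1)O | intermediate
13 | methyl (2S,3S)-2-(3,4-dimethoxyphenyl)-3-(3,5-dimethoxyphenyl)-2,3-dihydro-1-benzofuran-5-carboxylate | COC(=O)c1ccc2c(c1)[C@H](c1cc(OC)cc(OC)c1)[C@@H](c1ccc(OC)c(OC)c1)O2 | intermediate
14 | [(2S,3S)-2-(3,4-dimethoxyphenyl)-3-(3,5-dimethoxyphenyl)-2,3-dihydro-1-benzofuran-5-yl]methanol | OCc1ccc2c(c1)[C@H](c1cc(OC)cc(OC)c1)[C@@H](c1ccc(OC)c(OC)c1)O2 | intermediate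
15 | (2S,3S)-2-(3,4-dimethoxyphenyl)-3-(3,5-dimethoxyphenyl)-2,3-dihydro-1-benzofuran-5-carbaldehyde | O=Cc1ccc2c(c1)[C@H](c1cc(OC)cc(OC)c1)[C@@H](c1ccc(OC)c(OC)c1)O2 | intermediate
16 | diethyl [(3,5-dimethoxyphenyl)methyl]phosphonate | CCOP(=O)(OCC)Cc1cc(OC)cc(OC)c1 | starting material
17 | (2S,3S)-2-(3,4-dimethoxyphenyl)-3-(3,5-dimethoxyphenyl)-5-[(E)-2-(3,5-dimethoxyphenyl)ethenyl]-2,3-dihydro-1-benzofuran | COc1cc(OC)cc(/C=C/c2ccc3c(c2)[C@H](c2cc(OC)cc(OC)c2)[C@@H](c2ccc(OC)c(OC)c2)O3)c1 | intermediate
18 | 5-[(E)-2-[(2S,3S)-2-(3,4-dihydroxyphenyl)-3-(3,5-dihydroxyphenyl)-2,3-dihydro-1-benzofuran-5-yl]ethenyl]benzene-1,3-diol | Oc1cc(O)cc(/C=C/c2ccc3c(c2)[C@H](c2cc(O)cc(O)c2)[C@@H](c2ccc(O)c(O)c2)O3)c1 | target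

## Step count and least certain steps

Total: 10 steps. Longest linear sequence: 9 steps (1 → 2 → 5 → 11 → 12 → 13 → 14 → 15 → 17 → 18; steps 1, 2, 4–10).

**Step 4 (key step).** Three processes can erode it. The conjugated, aryl-substituted alkene of 10 may bind the cationic palladium complex sluggishly, so that direct transmetallation from boron (Suzuki–Miyaura transfer) competes. The benzylic palladium intermediate may lose a β-hydride before reductive elimination. Facial selectivity may be lower with a 2-aryl than with a 2-alkyl substituent. The fallback abandons the three-component coupling for ketone chemistry; it sets out from triflate 7 and comes back at alcohol 12. Commercial 3′,4′-dimethoxyacetophenone is mono-arylated with 1-bromo-3,5-dimethoxybenzene (Pd(OAc)2, XPhos, NaOt-Bu, toluene) to the deoxybenzoin 1-(3,4-dimethoxyphenyl)-2-(3,5-dimethoxyphenyl)ethan-1-one F1. A second α-arylation with 7 (Pd(OAc)2, XPhos, K3PO4, toluene) gives racemic methyl 3-[2-(3,4-dimethoxyphenyl)-1-(3,5-dimethoxyphenyl)-2-oxoethyl]-4-fluorobenzoate F2, the ketone of Alternative 3. Asymmetric transfer hydrogenation under dynamic kinetic resolution (RuCl(p-cymene)[(S,S)-TsDPEN], HCO2H/Et3N) should give the anti alcohol 12. Any syn alcohol would end as the cis isomer of 13 and be separated there.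

**Step 10.** Lewis-acid coordination at O1 can ionise the C2–O1 bond, since the para oxygen of ring B stabilises the benzylic cation. The opened species can lose configuration at C2, eliminate towards a triarylethene, or be captured by the electron-rich stilbene of a second molecule. HBr set free on quenching can also add to the stilbene. The fallback moves the ether cleavage to a stage without a stilbene and finishes with fluoride; it sets out from aldehyde 15 and comes back at 18.
- BBr3 on 15 gives (2S,3S)-2-(3,4-dihydroxyphenyl)-3-(3,5-dihydroxyphenyl)-2,3-dihydro-1-benzofuran-5-carbaldehyde F3. Here an opened cation can only reclose to the trans ring, because C3 is untouched and no alkene is present.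
- TBSCl and imidazole in DMF give the tetrakis(tert-butyldimethylsilyl) ether of that aldehyde F4.
- Wittig methylenation (Ph3P=CH2, THF) gives the corresponding 5-ethenyl-2,3-dihydro-1-benzofuran tetrakis(silyl ether) F5.
- A Heck reaction with commercial 5-iodobenzene-1,3-diol (Pd(OAc)2, P(o-tol)3, Et3N, MeCN, 80 °C) gives the (E)-stilbene 5-[(E)-2-[(2S,3S)-2-[3,4-bis(tert-butyldimethylsilyloxy)phenyl]-3-[3,5-bis(tert-butyldimethylsilyloxy)phenyl]-2,3-dihydro-1-benzofuran-5-yl]ethenyl]benzene-1,3-diol F6. Partial loss of silyl groups here is of no consequence.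
- Et3N·3HF in THF removes the silyl groups and gives 18.

**Step 5.** Peroxide attack at the hindered boron of 11 may be slow in the buffered medium, which leaves time for saponification of the methyl ester or for protodeboronation of the benzylic C–B bond. The fallback accepts loss of the ester and restores it; it sets out from 11 and comes back at 12. Forcing oxidation (3 M NaOH, 30% H2O2, THF, 0 °C → rt) oxidises and saponifies to 3-[(1S,2S)-2-(3,4-dimethoxyphenyl)-1-(3,5-dimethoxyphenyl)-2-hydroxyethyl]-4-fluorobenzoic acid F7. Esterification with trimethylsilyldiazomethane in toluene/methanol returns 12.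

**Step 2.** The exchange from the catechol ester 4 to the tertiary diol 2 may stop at an equilibrium mixture, and the uncatalysed background hydroboration may give some of the internal regioisomer, both of which complicate purification of 5. The fallback changes the boron carrier; it sets out from alkyne 3 (and diol 2) and comes back at 5. Hydroboration with pinacolborane (Cp2Zr(H)Cl 5 mol%, Et3N 10 mol%, 60 °C) gives 2-[(E)-2-(3,5-dimethoxyphenyl)ethenyl]-4,4,5,5-tetramethyl-1,3,2-dioxaborolane F8. KHF2 in aqueous methanol converts it into crystalline potassium [(E)-2-(3,5-dimethoxyphenyl)ethenyl]trifluoroborate F9. Fluoride abstraction with Me3SiCl in acetonitrile in the presence of diol 2 then gives 5.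

## Further compounds

F1 | step 4 | 1-(3,4-dimethoxyphenyl)-2-(3,5-dimethoxyphenyl)ethan-1-one | COc1cc(OC)cc(CC(=O)c2ccc(OC)c(OC)c2)c1
F2 | step 4 | methyl 3-[2-(3,4-dimethoxyphenyl)-1-(3,5-dimethoxyphenyl)-2-oxoethyl]-4-fluorobenzoate (racemic) | COC(=O)c1ccc(F)c(c1)C(c1cc(OC)cc(OC)c1)C(=O)c1ccc(OC)c(OC)c1
F3 | step 10 | (2S,3S)-2-(3,4-dihydroxyphenyl)-3-(3,5-dihydroxyphenyl)-2,3-dihydro-1-benzofuran-5-carbaldehyde | O=Cc1ccc2c(c1)[C@H](c1cc(O)cc(O)c1)[C@@H](c1ccc(O)c(O)c1)O2
F4 | step 10 | (2S,3S)-2-[3,4-bis(tert-butyldimethylsilyloxy)phenyl]-3-[3,5-bis(tert-butyldimethylsilyloxy)phenyl]-2,3-dihydro-1-benzofuran-5-carbaldehyde | O=Cc1ccc2c(c1)[C@H](c1cc(O[Si](C)(C)C(C)(C)C)cc(O[Si](C)(C)C(C)(C)C)c1)[C@@H](c1ccc(O[Si](C)(C)C(C)(C)C)c(O[Si](C)(C)C(C)(C)C)c1)O2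
F5 | step 10 | (2S,3S)-2-[3,4-bis(tert-butyldimethylsilyloxy)phenyl]-3-[3,5-bis(tert-butyldimethylsilyloxy)phenyl]-5-ethenyl-2,3-dihydro-1-benzofuran | C=Cc1ccc2c(c1)[C@H](c1cc(O[Si](C)(C)C(C)(C)C)cc(O[Si](C)(C)C(C)(C)C)c1)[C@@H](c1ccc(O[Si](C)(C)C(C)(C)C)c(O[Si](C)(C)C(C)(C)C)c1)O2
F6 | step 10 | 5-[(E)-2-[(2S,3S)-2-[3,4-bis(tert-butyldimethylsilyloxy)phenyl]-3-[3,5-bis(tert-butyldimethylsilyloxy)phenyl]-2,3-dihydro-1-benzofuran-5-yl]ethenyl]benzene-1,3-diol | Oc1cc(O)cc(/C=C/c2ccc3c(c2)[C@H](c2cc(O[Si](C)(C)C(C)(C)C)cc(O[Si](C)(C)C(C)(C)C)c2)[C@@H](c2ccc(O[Si](C)(C)C(C)(C)C)c(O[Si](C)(C)C(C)(C)C)c2)O3)c1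
F7 | step 5 | 3-[(1S,2S)-2-(3,4-dimethoxyphenyl)-1-(3,5-dimethoxyphenyl)-2-hydroxyethyl]-4-fluorobenzoic acid | OC(=O)c1ccc(F)c(c1)[C@H](c1cc(OC)cc(OC)c1)[C@@H](c1ccc(OC)c(OC)c1)O
F8 | step 2 | 2-[(E)-2-(3,5-dimethoxyphenyl)ethenyl]-4,4,5,5-tetramethyl-1,3,2-dioxaborolane | COc1cc(OC)cc(c1)/C=C/B1OC(C)(C)C(C)(C)O1
F9 | step 2 | potassium [(E)-2-(3,5-dimethoxyphenyl)ethenyl]trifluoroborate | [K+].COc1cc(OC)cc(c1)/C=C/[B-](F)(F)F
A1 | alternative 1 | (2S)-6-bromo-2-(3,4-dimethoxyphenyl)-2,3-dihydro-4H-chromen-4-one | O=C1C[C@@H](c2ccc(OC)c(OC)c2)Oc2ccc(Br)cc12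
A2 | alternative 1 | methyl (2S,3S)-5-bromo-2-(3,4-dimethoxyphenyl)-2,3-dihydro-1-benzofuran-3-carboxylate | Brc1ccc2c(c1)[C@H](C(=O)OC)[C@@H](c1ccc(OC)c(OC)c1)O2
A3 | alternative 2 | (2R,3R)-2-[3,4-bis(methylsulfonyloxy)phenyl]-3-(3,5-dimethoxyphenyl)oxirane | COc1cc(OC)cc(c1)[C@H]1O[C@@H]1c1ccc(OS(C)(=O)=O)c(OS(C)(=O)=O)c1
A4 | alternative 2 | methyl 2-chloro-3-[(trifluoromethylsulfonyl)oxy]-4-(trimethylsilyl)benzoate | COC(=O)c1ccc([Si](C)(C)C)c(OS(=O)(=O)C(F)(F)F)c1Cl
A5 | alternative 2 | methyl (2S,3S)-2-[3,4-bis(methylsulfonyloxy)phenyl]-4-chloro-3-(3,5-dimethoxyphenyl)-2,3-dihydro-1-benzofuran-5-carboxylate | COC(=O)c1ccc2c(c1Cl)[C@H](c1cc(OC)cc(OC)c1)[C@@H](c1ccc(OS(C)(=O)=O)c(OS(C)(=O)=O)c1)O2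
A6 | alternative 3 | methyl 3-[2-(3,4-dimethoxyphenyl)-1-(3,5-dimethoxyphenyl)-2-oxoethyl]-4-fluorobenzoate (racemic) | COC(=O)c1ccc(F)c(c1)C(c1cc(OC)cc(OC)c1)C(=O)c1ccc(OC)c(OC)c1
A7 | alternative 3 | methyl (2S,3S)-2-(3,4-dimethoxyphenyl)-3-(3,5-dimethoxyphenyl)-2,3-dihydro-1-benzofuran-5-carboxylate (identical with 13) | COC(=O)c1ccc2c(c1)[C@H](c1cc(OC)cc(OC)c1)[C@@H](c1ccc(OC)c(OC)c1)O2
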